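Amounts first: the flask called north holds [Q] = 11 mM against [Z] = 33.0 mM, so Q, the smaller charge, is the limiting reagent, and its balance is the account to keep. Whatever part of the charge is not yet in D or E is the pool, and on the list of suspects the steps into D and E run one way, so further D has to come out of that pool.

| flask | Q | Z | L | X | temperature | remark | time |
|---|---|---|---|---|---|---|---|
| north | 11 mM | 33 mM | 1.1 mM | 8.5 µM | 25 °C | the very flask that is asked about, followed so far |  |
| south-east | 11 mM | 33 mM | 1.7 mM | 8.5 µM | 25 °C | run made earlier |  |
| flask | 11 mM | 33.0 mM | 1.1 mM | 8.5 µM | 25 °C |  | 2.5 h |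

| run | time / min | D / % | Q / % |
|---|---|---|---|
| north | 6.00 | 7 | 17 |
| north | 20.0 | 21 | 5 |
| north | 30.0 | 21 | 0 |
| north | 50.0 | 25 | 0 |
| north | 60.0 | 27 | 0 |
| north | 90.0 | 25 | 1 |
| south-east | 0.200 | 2 | 82 |
| south-east | 0.667 | 1 | 53 |
| south-east | 1.00 | 0 | 42 |
| south-east | 2.00 | 2 | 30 |
| south-east | 2.50 | 0 | 23 |
| south-east | 3.00 | 4 | 26 |

(standard deviation of a reading: 1.5 percentage points)

- noon: at 2.5 h add Z, 50.0% of the amount charged, then wait 2.5 h
- dusk: at 2.5 h add L, 100% of the amount charged, then wait 2.5 h
- winter: change nothing and wait 2.5 h more
- autumn: at 2.5 h raise the temperature by 15 K, then wait 2.5 h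
- spring: at 2.5 h take out 90% of the D then present, then wait 2.5 h

- D taken out counts as made
- on the list of suspects stand: Q + L <-> L + G; X + G <-> J; Z + J -> X + D; G -> E
- "the catalyst" is L with its forms; X is a second catalyst
- additions bring no volume worth counting
- the earlier runs do not show what temperature does; that part of a forecast is a guess

- D, in percent of the Q first charged, at 2.5 h
- the option that brings most further D ("none" if no option brings more than 2 percentage points) (noon / dusk / winter / autumn / spring / none)
- D present, with what was taken out counted in, in percent of the Q first charged, after autumn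
- D present, with what was taken out counted in, in percent of the Q first charged, after spring

What share of Q ends as D in the north run? From 30.0 min to 90.0 min the D readings average 24.5%, and I take that as the share and as my answer for "now".

Did D stop for want of Z? No, because that much D uses 8.17% of the Z charge, which leaves 91.8%, more than was used.

But G is never read, so how can the pool be known? The south-east run gives the link: L stands on both sides of its step, and Q levels there at 24.5% of the charge in the last two readings, which I take as Q's part of the pool. Some of the pool has left by then, so this part is a low estimate and the pool reckoned from it a high one.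

And how fast does the pool drain in the north flask? Q reads 17% at 6.00 min and 5% at 20.0 min, and moving both readings by a full scatter of 1.5 percentage points against the fall gives a cautious rate of 0.0621 min⁻¹; if Q keeps its part of the pool and that pace lasts to 2.5 h, I reckon the pool there at 0.00830%, while J, bounded by [X] = 8.5 µM, is at most 0.0773% of the charge.

So what can any option win? The share reaching D from a late pool may differ from the share of the whole run, so I count the pool and J whole as D, which gives 0.086 points, and this reserve, the further D obtainable if what is not yet in D or E all went to D, is below the 2 points that counts, so I say none, with autumn and spring staying at my 24.5%.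

The forecast gives 25% for "now", none as best, 25% after autumn and 25% after spring, holding that “the substrate is exhausted, not that the catalyst has died”; its "now" stands 0.5 points above mine, within one scatter.

The flask gives 25.3% at 2.5 h, 25.3% after autumn and 25.3% after spring, and the best option is none, with noon, dusk, winter, autumn and spring each bringing 0 points.

    Q + L ⇌ L + G (K = 2.90, k = 11.0 M⁻¹ s⁻¹, Ea = 45.0 kJ mol⁻¹, ΔH = −20.0 kJ mol⁻¹)
    X + G ⇌ J (K = 52000 M⁻¹, k = 580 M⁻¹ s⁻¹, Ea = 45.0 kJ mol⁻¹, ΔH = −20.0 kJ mol⁻¹)
    Z + J → X + D (k = 8.10 M⁻¹ s⁻¹, Ea = 41.0 kJ mol⁻¹)
    G → E (k = 0.00210 s⁻¹, Ea = 92.0 kJ mol⁻¹)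
    (constants at 25 °C)

The north flask is at rest by 150 min: Q reads 0%, G 0% and J 0% of the X charged, so the reserve, 0.086 points in my reckoning, comes to 0 points, with D at 25.3% and E at 74.7% closing the balance. The neighbour charged with [X] = 0.034 mM ends with D at 55.3% and E at 44.7%, yet its Q of 0%, G of 0% and J of 0% give a reserve of 0 points too. Ten times the time changes nothing in the north flask: at 1500 min D reads 25.3% and E 74.7%.

The data are calculated for substances that don't exist; noise was put on by code.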